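**Strategy**

The lactone ring (O1, C2, C3, C4, C5) carries its OCH2 carbon C5 on C4, and C4 is bonded to the carbinol carbon C7'. With C7' at the ketone oxidation level C4 becomes enolisable, so C5 can be supplied by formaldehyde: one aldol forms C4–C5 and the new alkoxide closes O1–C2 onto a C2 methyl ester, creating the ring and the trans C3/C4 relationship in a single operation. The precursor is an open-chain γ-keto ester whose only stereocentre, C3, comes from an oxazolidinone-directed enolate alkylation with an α-bromo ketone. Catalyst-controlled ketone reduction and debenzylation complete the synthesis.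

Key step: step 5

Remarks on the chemistry:
- Atom labels: O1, C2 (lactone carbonyl), C3 (arylmethyl-bearing), C4, C5 (OCH2), C7' (benzylic carbinol). The target is 3R,4R,7'S, with the C3 and C4 substituents trans.
- Assumption: dihydroferulic acid, (S)-4-benzyl-2-oxazolidinone, 2-bromo-1-(3,4-dimethoxyphenyl)ethanone and paraformaldehyde are taken as purchased.
- The phenol stays benzylated through step 6, because a free phenoxide would itself be hydroxymethylated by formaldehyde.
- The acyl group of the key-step precursor is the methyl ester, not the imide, because a more activated acyl group invites enol-lactone formation and loss of C3.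

**Route**

Step 1
Reactants: 1 dihydroferulic acid [3-(4-hydroxy-3-methoxyphenyl)propanoic acid]
Product: 3 3-(4-benzyloxy-3-methoxyphenyl)propanoic acid, via benzyl 3-(4-benzyloxy-3-methoxyphenyl)propanoate 2 (not isolated)
Conditions: BnBr (2.2 equiv), K2CO3, DMF, 60 °C; then NaOH, MeOH/H2O, 60 °C; HCl work-up
Reagents that add atoms: benzyl bromide BrCc1ccccc1; sodium hydroxide [Na+].[OH-] (its oxygen replaces the benzyloxy oxygen of the ester)
Why: Williamson O-benzylation of the phenoxide (the carboxylate is benzylated too), followed by saponification of the benzyl ester in the same pot, should leave only the base-stable aryl benzyl ether.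

Step 2
Reactants: 3 3-(4-benzyloxy-3-methoxyphenyl)propanoic acid; 4 (S)-4-benzyl-2-oxazolidinone
Product: 6 (S)-4-benzyl-3-[3-(4-benzyloxy-3-methoxyphenyl)propanoyl]oxazolidin-2-one, via mixed pivalic anhydride 5 (not isolated)
Conditions: t-BuCOCl, Et3N, THF, −20 °C; then 4, LiCl, −20 °C to rt
Reagents that add atoms: none
Why: N-acylation of the oxazolidinone through a mixed pivalic anhydride, in which the hindered pivaloyl carbonyl steers the LiCl-activated oxazolidinone to the arylpropanoyl carbonyl and no strong base is needed.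

Step 3
Reactants: 6 (S)-4-benzyl-3-[3-(4-benzyloxy-3-methoxyphenyl)propanoyl]oxazolidin-2-one; 7 bromoacetoveratrone [2-bromo-1-(3,4-dimethoxyphenyl)ethan-1-one]
Product: 9 (S)-4-benzyl-3-[(R)-2-(4-benzyloxy-3-methoxybenzyl)-4-(3,4-dimethoxyphenyl)-4-oxobutanoyl]oxazolidin-2-one, via sodium Z-enolate 8 (not isolated)
Conditions: NaN(SiMe3)2, THF, −78 °C; then 7, −78 to −40 °C; AcOH quench
Reagents that add atoms: none
Why: Evans asymmetric alkylation, in which the benzyl group on the oxazolidinone ring blocks one face of the sodium-chelated Z-enolate, so the highly SN2-reactive phenacyl-type bromide is attacked from the open face and C3 is set as R.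

Step 4
Reactants: 9 (S)-4-benzyl-3-[(R)-2-(4-benzyloxy-3-methoxybenzyl)-4-(3,4-dimethoxyphenyl)-4-oxobutanoyl]oxazolidin-2-one
Product: 10 methyl (R)-2-(4-benzyloxy-3-methoxybenzyl)-4-(3,4-dimethoxyphenyl)-4-oxobutanoate
Conditions: MeMgBr, MeOH, CH2Cl2, 0 °C (gives MeOMgBr); then 9, 0 °C; 1 M HCl quench
Reagents that add atoms: methanol CO (delivered as methoxymagnesium bromide)
Why: Transesterification of the N-acyl oxazolidinone with methoxymagnesium bromide, where magnesium chelation activates the exocyclic imide carbonyl so the auxiliary is exchanged for OMe under weakly basic conditions that should not touch the C3–H.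

Step 5
Reactants: 10 methyl (R)-2-(4-benzyloxy-3-methoxybenzyl)-4-(3,4-dimethoxyphenyl)-4-oxobutanoate; 11 formaldehyde (charged as paraformaldehyde)
Product: 13 (3R,4R)-3-(4-benzyloxy-3-methoxybenzyl)-4-(3,4-dimethoxybenzoyl)dihydrofuran-2(3H)-one, via hydroxymethyl keto ester 12 (not isolated)
Conditions: (CH2O)n (1.1 equiv CH2O), K2CO3 (20 mol %), MeOH/THF, 0 °C to rt; AcOH quench
Reagents that add atoms: none
Why: Catalytic carbonate/methoxide deprotonates C4, the only enolisable position of the aryl ketone and several pKa units more acidic than the ester α-CH at C3, and the enolate adds to formaldehyde in a crossed aldol that forms C4–C5. The primary alkoxide of 12 then displaces methoxide from the C2 ester in a 5-exo-trig acyl substitution (O1–C2), which pulls the reversible hydroxymethylation forward; the closest known reaction type is the formaldehyde hydroxymethylation–lactonisation of β-aroylpropionates to β-aroyl-γ-butyrolactones. The new stereocentre C4 stays enolisable beside the ketone and is therefore set thermodynamically, trans to the C3 arylmethyl group, which this weak base should not epimerise. Single addition is secured by about one equivalent of formaldehyde and by the hindered tertiary C4–H of 13, whose aldol would give a congested and readily reversible quaternary adduct. Ring-opening β-elimination of O1 from the C4 enolate is the reverse of a 5-endo-trig closure and is stereoelectronically disfavoured, because the C5–O1 bond lies close to the enolate plane. Methanol as solvent with a methyl ester makes any transesterification degenerate.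

Step 6
Reactants: 13 (3R,4R)-3-(4-benzyloxy-3-methoxybenzyl)-4-(3,4-dimethoxybenzoyl)dihydrofuran-2(3H)-one
Product: 14 (3R,4R)-3-(4-benzyloxy-3-methoxybenzyl)-4-[(S)-(3,4-dimethoxyphenyl)(hydroxy)methyl]dihydrofuran-2(3H)-one
Conditions: (R)-2-methyl-CBS-oxazaborolidine (30 mol %), BH3·SMe2, THF, −20 °C; MeOH quench
Reagents that add atoms: none
Why: Corey–Bakshi–Shibata reduction, in which the aryl group takes the large-group position on the catalyst so the (R)-catalyst should deliver hydride to the face that gives the 7'S alcohol (the sense of acetophenone to (S)-1-phenylethanol), a Felkin–Anh bias with C3 as the larger α-substituent is expected to point the same way, and the non-basic medium leaves the epimerisable C4 and the lactone untouched.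

Step 7
Reactants: 14 (3R,4R)-3-(4-benzyloxy-3-methoxybenzyl)-4-[(S)-(3,4-dimethoxyphenyl)(hydroxy)methyl]dihydrofuran-2(3H)-one
Product: 15 (3R,4R)-4-[(S)-(3,4-dimethoxyphenyl)(hydroxy)methyl]-3-(4-hydroxy-3-methoxybenzyl)dihydrofuran-2(3H)-one
Conditions: H2 (1 atm), Pd/C, EtOAc, rt, stopped at full conversion
Reagents that add atoms: none
Why: Hydrogenolysis of the aryl benzyl ether over Pd/C in a neutral solvent, which should be much faster than C–O cleavage of the secondary benzylic alcohol in the absence of acid and avoids both base-induced translactonisation onto O7' and acid-induced ionisation at C7'.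

**Compound list**

1 | dihydroferulic acid, 3-(4-hydroxy-3-methoxyphenyl)propanoic acid | COc1cc(CCC(=O)O)ccc1O | starting material
2 | benzyl 3-(4-benzyloxy-3-methoxyphenyl)propanoate (formed in situ) | COc1cc(CCC(=O)OCc2ccccc2)ccc1OCc1ccccc1 | intermediate
3 | 3-(4-benzyloxy-3-methoxyphenyl)propanoic acid | COc1cc(CCC(=O)O)ccc1OCc1ccccc1 | intermediate
4 | (S)-4-benzyl-2-oxazolidinone | O=C1N[C@@H](Cc2ccccc2)CO1 | starting material
5 | 3-(4-benzyloxy-3-methoxyphenyl)propanoic pivalic anhydride (formed in situ) | COc1cc(CCC(=O)OC(=O)C(C)(C)C)ccc1OCc1ccccc1 | intermediate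
6 | (S)-4-benzyl-3-[3-(4-benzyloxy-3-methoxyphenyl)propanoyl]oxazolidin-2-one | COc1cc(CCC(=O)N2C(=O)OC[C@@H]2Cc2ccccc2)ccc1OCc1ccccc1 | intermediate
7 | bromoacetoveratrone, 2-bromo-1-(3,4-dimethoxyphenyl)ethan-1-one | COc1ccc(C(=O)CBr)cc1OC | starting material
8 | sodium (Z)-enolate of 6 (formed in situ) | [Na+].[O-]/C(=C\Cc1ccc(OCc2ccccc2)c(OC)c1)N1C(=O)OC[C@@H]1Cc1ccccc1 | intermediate
9 | (S)-4-benzyl-3-[(R)-2-(4-benzyloxy-3-methoxybenzyl)-4-(3,4-dimethoxyphenyl)-4-oxobutanoyl]oxazolidin-2-one | COc1cc(C[C@H](CC(=O)c2ccc(OC)c(OC)c2)C(=O)N2C(=O)OC[C@@H]2Cc2ccccc2)ccc1OCc1ccccc1 | intermediate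
10 | methyl (R)-2-(4-benzyloxy-3-methoxybenzyl)-4-(3,4-dimethoxyphenyl)-4-oxobutanoate (key-step precursor) | COc1cc(C[C@H](CC(=O)c2ccc(OC)c(OC)c2)C(=O)OC)ccc1OCc1ccccc1 | intermediate
11 | formaldehyde (charged as paraformaldehyde) | C=O | starting material
12 | methyl (2R,3R)-2-(4-benzyloxy-3-methoxybenzyl)-4-(3,4-dimethoxyphenyl)-3-(hydroxymethyl)-4-oxobutanoate (aldol adduct, formed in situ; drawn as the epimer that closes to 13, the carbon next to the ketone equilibrates) | COc1cc(C[C@@H](C(=O)OC)[C@H](CO)C(=O)c2ccc(OC)c(OC)c2)ccc1OCc1ccccc1 | intermediate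
13 | (3R,4R)-3-(4-benzyloxy-3-methoxybenzyl)-4-(3,4-dimethoxybenzoyl)dihydrofuran-2(3H)-one (key-step product) | COc1cc(C[C@H]2C(=O)OC[C@@H]2C(=O)c2ccc(OC)c(OC)c2)ccc1OCc1ccccc1 | intermediate
14 | (3R,4R)-3-(4-benzyloxy-3-methoxybenzyl)-4-[(S)-(3,4-dimethoxyphenyl)(hydroxy)methyl]dihydrofuran-2(3H)-one | COc1cc(C[C@H]2C(=O)OC[C@@H]2[C@H](O)c2ccc(OC)c(OC)c2)ccc1OCc1ccccc1 | intermediate
15 | (3R,4R)-4-[(S)-(3,4-dimethoxyphenyl)(hydroxy)methyl]-3-(4-hydroxy-3-methoxybenzyl)dihydrofuran-2(3H)-one | COc1cc(C[C@H]2C(=O)OC[C@@H]2[C@H](O)c2ccc(OC)c(OC)c2)ccc1O | target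

**Step count**

Total steps: 7. Longest linear sequence: 7 steps (1 to 15).

**Steps most likely to fail**

1. Step 5 (aldol–lactonisation). What may go wrong: dehydration of the aldol adduct or ring-opening β-elimination competing with lactonisation, a second hydroxymethylation at C4, or incomplete equilibration to the trans isomer. The fallback sets out from 10 and rejoins the route at 13; it replaces the free enolate by a neutral enol equivalent and the base by a Lewis acid. Soft enolisation of 10 (Me3SiOTf, Et3N, CH2Cl2, 0 °C; the ketone reacts, the ester does not) should give the silyl enol ether methyl (R,Z)-2-(4-benzyloxy-3-methoxybenzyl)-4-(3,4-dimethoxyphenyl)-4-[(trimethylsilyl)oxy]but-3-enoate F1. A Mukaiyama aldol of this enol ether with aqueous formaldehyde under Yb(OTf)3 catalysis (THF/H2O, rt) should give the hydroxymethyl keto ester 12, with single addition enforced by the one silyl group. Compound 12 is then lactonised with pyridinium p-toluenesulfonate in toluene at 60 °C. Any cis lactone (3R,4S)-3-(4-benzyloxy-3-methoxybenzyl)-4-(3,4-dimethoxybenzoyl)dihydrofuran-2(3H)-one F2 formed beside 13 is equilibrated at C4 with catalytic DBU in CH2Cl2, which returns the material to 13.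

2. Step 3 (enolate alkylation with the α-bromo ketone). What may go wrong: proton transfer from the acidic α-bromo ketone to the enolate, or attack at the ketone carbonyl (Darzens-type) in place of SN2 displacement. The fallback sets out from 6 and rejoins the route at 9; it masks the ketone as a 1,1-disubstituted alkene. The sodium enolate of 6 is alkylated with 2,3-dibromopropene (NaN(SiMe3)2, THF, −78 °C, same facial control) to give (S)-4-benzyl-3-[(R)-2-(4-benzyloxy-3-methoxybenzyl)-4-bromopent-4-enoyl]oxazolidin-2-one F3. Suzuki–Miyaura coupling of the vinyl bromide with (3,4-dimethoxyphenyl)boronic acid (Pd(PPh3)4, a zerovalent palladium complex, K3PO4, dioxane, 80 °C) should give (S)-4-benzyl-3-[(R)-2-(4-benzyloxy-3-methoxybenzyl)-4-(3,4-dimethoxyphenyl)pent-4-enoyl]oxazolidin-2-one F4. Lemieux–Johnson cleavage of the alkene (OsO4 cat., NaIO4, 2,6-lutidine, dioxane/H2O) then unveils the aryl ketone and gives 9.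

3. Step 6 (ketone reduction). What may go wrong: poor facial selectivity, because the branched stereogenic carbon C4 competes with the aryl group for the large-group position on the catalyst. The fallback sets out from 13 and rejoins the route at 14; it relies on separation and stereochemical correction instead of catalyst control. Hydride reduction under substrate control (NaBH4, CeCl3·7H2O, MeOH/CH2Cl2, −78 °C) should give 14 together with its epimer (3R,4R)-3-(4-benzyloxy-3-methoxybenzyl)-4-[(R)-(3,4-dimethoxyphenyl)(hydroxy)methyl]dihydrofuran-2(3H)-one F5, to be separated by chromatography. The epimer is inverted by Mitsunobu esterification (ClCH2CO2H, PPh3, DIAD, THF, 0 °C) to (S)-(3,4-dimethoxyphenyl)[(3R,4R)-4-(4-benzyloxy-3-methoxybenzyl)-5-oxooxolan-3-yl]methyl chloroacetate F6. The chloroacetyl group is removed with thiourea (NaHCO3, EtOH, 50 °C), conditions mild enough to spare the lactone, to give 14.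

**Further compounds**

F1 | step 5 | methyl (R,Z)-2-(4-benzyloxy-3-methoxybenzyl)-4-(3,4-dimethoxyphenyl)-4-[(trimethylsilyl)oxy]but-3-enoate | COc1cc(C[C@H](/C=C(\O[Si](C)(C)C)c2ccc(OC)c(OC)c2)C(=O)OC)ccc1OCc1ccccc1
F2 | step 5 | (3R,4S)-3-(4-benzyloxy-3-methoxybenzyl)-4-(3,4-dimethoxybenzoyl)dihydrofuran-2(3H)-one | COc1cc(C[C@H]2C(=O)OC[C@H]2C(=O)c2ccc(OC)c(OC)c2)ccc1OCc1ccccc1
F3 | step 3 | (S)-4-benzyl-3-[(R)-2-(4-benzyloxy-3-methoxybenzyl)-4-bromopent-4-enoyl]oxazolidin-2-one | COc1cc(C[C@H](CC(Br)=C)C(=O)N2C(=O)OC[C@@H]2Cc2ccccc2)ccc1OCc1ccccc1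
F4 | step 3 | (S)-4-benzyl-3-[(R)-2-(4-benzyloxy-3-methoxybenzyl)-4-(3,4-dimethoxyphenyl)pent-4-enoyl]oxazolidin-2-one | COc1cc(C[C@H](CC(=C)c2ccc(OC)c(OC)c2)C(=O)N2C(=O)OC[C@@H]2Cc2ccccc2)ccc1OCc1ccccc1
F5 | step 6 | (3R,4R)-3-(4-benzyloxy-3-methoxybenzyl)-4-[(R)-(3,4-dimethoxyphenyl)(hydroxy)methyl]dihydrofuran-2(3H)-one | COc1cc(C[C@H]2C(=O)OC[C@@H]2[C@@H](O)c2ccc(OC)c(OC)c2)ccc1OCc1ccccc1
F6 | step 6 | (S)-(3,4-dimethoxyphenyl)[(3R,4R)-4-(4-benzyloxy-3-methoxybenzyl)-5-oxooxolan-3-yl]methyl chloroacetate | COc1cc(C[C@H]2C(=O)OC[C@@H]2[C@H](OC(=O)CCl)c2ccc(OC)c(OC)c2)ccc1OCc1ccccc1
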